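(Its constants were drawn at random within sensible limits.)

In this closed, stirred vessel gas crosses from the held gas phase into the solution, the catalyst turns substrate and dissolved gas into target, added ligand shuts catalyst away as idle complex, and target isomerises.

    gas phase ⇌ dissolved gas, rate k1*(csat - [dissolved gas]) (k1 = 6.87 /s, csat = 0.33 mM)
    substrate + dissolved gas + catalyst → catalyst + target (k2 = 8.63 × 10⁷ /M²/s)
    catalyst + added ligand ⇌ idle complex, settled at all times (K3 = 2.6 × 10⁶ /M)
    target ⇌ isomer of the product (K4 = 0.58, k4 = 0.607 /s)

substrate 10 mM; gas phase 0.33 mM (held); catalyst 0.1 mol%; added ligand 19 µM; time 8.0 s

- target at 8.0 s, in percent of the substrate charged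
- concentration of dissolved gas in solution at 8.0 s, in percent of saturation

I turn the question round. The opposite outcome, a flask with catalyst left over once the added ligand is bound up, asks for less added ligand than catalyst. This flask has 19 µM of added ligand against 10.0 µM of catalyst, more ligand than catalyst.

I solve both ends. With ligand in excess, the ligand left after one-for-one binding holds the free catalyst near one part in one plus K3 times that leftover. With catalyst in excess, the free part is what the ligand charge leaves unbound. The quadratic balance of step 3 joins the two ends and leaves 3.93% of the catalyst charge unbound, and this free fraction is the quantity I carry.

With it, I reckon the gas used up at 0.339 /s, slower than the transfer at 6.87 /s, so my estimate for the solution is 95.3% of saturation. My estimate for the substrate converted is then 8.19% of its charge. The isomer balance relaxes with a half-life of 0.419 s, shorter than the run, so I keep one part in 1.58 as target: 5.18%.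

The forecast gives 5.3% and 95.6%, reasoning that “only about 4% is active”; both numbers stand slightly above mine.

The simulation gives 5.32% and 95.6%. In this flask the binding into idle complex and the short time act together on target: without the binding target reaches 47.8% at 8.0 s, and with it, left for 80.0 s, 36.8%. The neighbour with 0.4 mol% of catalyst holds 40.0 µM, more catalyst than added ligand. The same quadratic gives that neighbour a free fraction of 53.3% against 3.93% in this flask, and the neighbour's target stands at 58.6%.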